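**Retrosynthetic overview**
1. Numbering: hydrindane C1, C2, C3, C3a, C4–C7, C7a; C8 is the acetoxy carbon; ring B is C1′–C6′. The strategy rests on ring B: C1′ (tertiary carbinol), C2′ (CH2), C3′ (gem-dimethyl) and C4′ (CHBr) are the imprint of a bromonium cyclization, so ring B is cut at C2′–C3′, C4′–Br and C1′–OH back to a 6-methylhepta-1,5-dien-2-yl chain on C8 and is closed last, by a vanadium bromoperoxidase.
2. C8–C1′: Nozaki–Hiyama–Kishi coupling of a trans-hydrindane-1-carbaldehyde with 6-methylhepta-1,5-dien-2-yl triflate; C8 is then set by oxidation and Luche reduction and acetylated.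
3. Five-membered ring: the C1–C2 bond comes from a SmI2 Reformatsky aldol between an α-bromo ester arm on C7a and an aldehyde arm on C3a; a lipase resolution of the resulting carbinol fixes the absolute configuration.
4. Six-membered ring: the C3a–C7a bond and C4–Br come from a bromonium cyclization of an acyclic (E)-alkenyl β-keto ester; C7a–C1 by decarboxylative allylation; the C7 carbinol by equatorial methyl addition.
5. Order of ring formation: six-membered ring of the hydrindane, then its five-membered ring, then ring B.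

Key step: step 21

Assumption: the achiral reagent of step 4 gives racemic material, so compounds 8 to 18 are racemates (drawn as the enantiomer that is carried on) until the lipase resolution of step 13; the C7 oxygen is carried as its triethylsilyl ether, which is sturdier than a trimethylsilyl ether.

**Route**

Step 1
Reactants: 1 tert-butyl(but-3-yn-1-yloxy)diphenylsilane
Product: 3 (E)-5-[(tert-butyldiphenylsilyl)oxy]-3-methylpent-2-en-1-ol, via alkenyldimethylalane 2 (not isolated)
Conditions: Me3Al, Cp2ZrCl2 (25 mol %), CH2Cl2, 23 °C; then n-BuLi, THF, −78 °C; (CH2O)n, −78 → 23 °C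
Reagents that add atoms: trimethylaluminium C[Al](C)C; paraformaldehyde (as formaldehyde) C=O
Why: Negishi carboalumination adds methyl and aluminium syn across the terminal alkyne (methyl to the internal carbon) and the derived alanate is hydroxymethylated with retention, which fixes the (E) alkene that later puts the arm equatorial and the methyl axial at C3a.

Step 2
Reactants: 3 (E)-5-[(tert-butyldiphenylsilyl)oxy]-3-methylpent-2-en-1-ol
Product: 4 (E)-[(5-bromo-3-methylpent-3-en-1-yl)oxy](tert-butyl)diphenylsilane
Conditions: CBr4, PPh3, CH2Cl2, 0 °C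
Reagents that add atoms: carbon tetrabromide BrC(Br)(Br)Br
Why: The Appel reaction converts the primary allylic alcohol into the bromide under neutral conditions, without allylic transposition and without loss of the silyl ether.

Step 3
Reactants: 5 allyl acetoacetate (prop-2-en-1-yl 3-oxobutanoate); 4 (E)-[(5-bromo-3-methylpent-3-en-1-yl)oxy](tert-butyl)diphenylsilane
Product: 7 allyl (E)-9-[(tert-butyldiphenylsilyl)oxy]-7-methyl-3-oxonon-6-enoate, via acetoacetate dianion 6 (not isolated)
Conditions: 5, NaH, THF, 0 °C; n-BuLi, 0 °C; then 4, 0 → 23 °C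
Reagents that add atoms: none
Why: γ-Alkylation of the acetoacetate dianion by the primary allylic bromide (SN2) builds the chain and leaves the β-keto ester as the carbon nucleophile for the six-membered ring and the allyl ester for step 5.

Step 4
Reactants: 7 allyl (E)-9-[(tert-butyldiphenylsilyl)oxy]-7-methyl-3-oxonon-6-enoate
Product: 8 racemic allyl 3-bromo-2-methyl-6-oxo-2-[2-(tert-butyldiphenylsilyloxy)ethyl]cyclohexane-1-carboxylate (Br equatorial cis to the ring methyl; ester equatorial)
Conditions: Et2SBr·SbCl5Br (1.05 equiv), MeNO2, −25 °C, 5 min; aq NaHCO3/Na2SO3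
Reagents that add atoms: bromodiethylsulfonium bromopentachloroantimonate CC[S+](Br)CC.[Sb-](Cl)(Cl)(Cl)(Cl)(Cl)Br
Why: Bromonium-induced cation–olefin cyclization terminated by the β-keto ester enol (the bromenium counterpart of the Lewis-acid and mercury-salt cyclizations of 3-oxo-6-enoates): bromenium goes to the trisubstituted alkene and not to the electron-poor allyl ester alkene, the enol carbon C7a opens the bromonium ion at C3a through a chair, anti addition across the (E) alkene puts Br equatorial at C4 and cis to the axial C3a methyl with the arm equatorial, and the C7a ester settles equatorial by enolization; the reagent is achiral, so 8 is racemic.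

Step 5
Reactants: 8 racemic allyl 3-bromo-2-methyl-6-oxo-2-[2-(tert-butyldiphenylsilyloxy)ethyl]cyclohexane-1-carboxylate
Product: 9 racemic 2-allyl-4-bromo-3-methyl-3-[2-(tert-butyldiphenylsilyloxy)ethyl]cyclohexan-1-one (allyl equatorial and trans to the arm; C7a–H axial)
Conditions: Pd(PPh3)4 (5 mol %), THF, 23 °C; then TsOH·H2O (10 mol %), CHCl3, 40 °C
Reagents that add atoms: none
Why: Decarboxylative allylation of Tsuji–Trost type: oxidative addition of the allyl ester to Pd(PPh3)4, loss of CO2 and recombination of the palladium enolate with the allyl fragment form the C7a–C1 bond regiospecifically, and acid-mediated enolization (no enolate, hence no displacement of the C4 bromide) then moves the allyl group to the equatorial position.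

Step 6
Reactants: 9 racemic 2-allyl-4-bromo-3-methyl-3-[2-(tert-butyldiphenylsilyloxy)ethyl]cyclohexan-1-one
Product: 10 racemic 2-allyl-4-bromo-1,3-dimethyl-3-[2-(tert-butyldiphenylsilyloxy)ethyl]cyclohexan-1-ol (C7 hydroxyl axial; cis to the C3a methyl and to the allyl group)
Conditions: MeMgBr, CeCl3, THF, −78 °C
Reagents that add atoms: methylmagnesium bromide C[Mg]Br
Why: Cerium-mediated Grignard 1,2-addition: the chair is locked by the equatorial allyl, arm and bromine, the axial C3a methyl blocks axial attack at C7, so methyl enters equatorially and the C7 oxygen ends axial as in the target, while CeCl3 suppresses enolization.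

Step 7
Reactants: 10 racemic 2-allyl-4-bromo-1,3-dimethyl-3-[2-(tert-butyldiphenylsilyloxy)ethyl]cyclohexan-1-ol
Product: 11 racemic 2-allyl-4-bromo-3-(2-hydroxyethyl)-1,3-dimethylcyclohexan-1-ol
Conditions: Bu4NF, THF, 23 °C
Reagents that add atoms: none
Why: Fluoride-mediated desilylation frees the primary alcohol; the equatorial bromide has no antiperiplanar hydrogen and should resist elimination.

Step 8
Reactants: 11 racemic 2-allyl-4-bromo-3-(2-hydroxyethyl)-1,3-dimethylcyclohexan-1-ol
Product: 12 racemic 2-allyl-4-bromo-1,3-dimethyl-1-(triethylsilyloxy)-3-[2-(triethylsilyloxy)ethyl]cyclohexane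
Conditions: Et3SiOTf (2.5 equiv), 2,6-lutidine, CH2Cl2, −78 → 0 °C
Reagents that add atoms: triethylsilyl triflate CC[Si](CC)(CC)OS(=O)(=O)C(F)(F)F
Why: Silylation with a silyl triflate and a hindered base covers the primary and the hindered tertiary hydroxyl; the tertiary ether must be in place before C8 becomes an ester, because the cis C7 hydroxyl would otherwise lactonize onto it.

Step 9
Reactants: 12 racemic 2-allyl-4-bromo-1,3-dimethyl-1-(triethylsilyloxy)-3-[2-(triethylsilyloxy)ethyl]cyclohexane
Product: 13 racemic methyl 2-[3-bromo-2,6-dimethyl-6-(triethylsilyloxy)-2-[2-(triethylsilyloxy)ethyl]cyclohexyl]acetate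
Conditions: O3, NaOH (2.5 M in MeOH), CH2Cl2, −78 °C
Reagents that add atoms: ozone [O-][O+]=O; methanol CO
Why: Ozonolysis in methanolic NaOH turns the terminal alkene directly into the methyl ester (the hemiacetal anion of the first-formed aldehyde is oxidized by ozone), which gives C8 at the ester level with C1 as its α-carbon.

Step 10
Reactants: 13 racemic methyl 2-[3-bromo-2,6-dimethyl-6-(triethylsilyloxy)-2-[2-(triethylsilyloxy)ethyl]cyclohexyl]acetate
Product: 15 racemic methyl 2-bromo-2-[3-bromo-2,6-dimethyl-6-(triethylsilyloxy)-2-[2-(triethylsilyloxy)ethyl]cyclohexyl]acetate (both epimers at the new CHBr), via trimethylsilyl ketene acetal 14 (not isolated)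
Conditions: LiN(SiMe3)2, Me3SiCl, THF, −78 °C; then N-bromosuccinimide, −78 → 0 °C
Reagents that add atoms: N-bromosuccinimide O=C1CCC(=O)N1Br
Why: Enolization of the only ester, O-silylation and electrophilic bromination of the silyl ketene acetal install the α-bromine from which the C1 enolate can later be made under reducing, non-basic conditions; the configuration of this carbon is of no consequence.

Step 11
Reactants: 15 racemic methyl 2-bromo-2-[3-bromo-2,6-dimethyl-6-(triethylsilyloxy)-2-[2-(triethylsilyloxy)ethyl]cyclohexyl]acetate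
Product: 16 racemic methyl 2-bromo-2-[3-bromo-2,6-dimethyl-2-(2-oxoethyl)-6-(triethylsilyloxy)cyclohexyl]acetate
Conditions: (COCl)2, DMSO, CH2Cl2, −78 → −40 °C; Et3N, −78 → 0 °C
Reagents that add atoms: none
Why: Swern oxidation converts a primary triethylsilyl ether directly into the aldehyde (chloride-assisted loss of silicon from the primary oxygen, then the usual alkoxysulfonium fragmentation), while the hindered tertiary triethylsilyl ether is left alone.

Step 12
Reactants: 16 racemic methyl 2-bromo-2-[3-bromo-2,6-dimethyl-2-(2-oxoethyl)-6-(triethylsilyloxy)cyclohexyl]acetate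
Product: 18 racemic methyl (1S*,2R*,3aS*,4S*,7R*,7aS*)-4-bromo-2-hydroxy-3a,7-dimethyl-7-(triethylsilyloxy)octahydro-1H-indene-1-carboxylate, via samarium enolate 17 (not isolated)
Conditions: SmI2 (2.2 equiv), THF, −78 °C
Reagents that add atoms: none
Why: Intramolecular Reformatsky reaction mediated by samarium diiodide: two-electron reduction of the α-bromo ester gives the samarium enolate, which adds to the tethered aldehyde in a five-membered aldol closure through a closed metal-bridged transition state, so the C2 oxygen and the C1 ester should end cis, both on the face away from the axial C3a methyl and with the ester trans to C7; the unactivated secondary bromide is inert to SmI2 at this temperature.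

Step 13
Reactants: 18 racemic methyl (1S*,2R*,3aS*,4S*,7R*,7aS*)-4-bromo-2-hydroxy-3a,7-dimethyl-7-(triethylsilyloxy)octahydro-1H-indene-1-carboxylate
Product: 19 methyl (1S,2R,3aS,4S,7R,7aS)-2-acetoxy-4-bromo-3a,7-dimethyl-7-(triethylsilyloxy)octahydro-1H-indene-1-carboxylate
Conditions: lipase PS (Burkholderia cepacia), vinyl acetate, tBuOMe, 35 °C, stopped near half conversion
Reagents that add atoms: vinyl acetate CC(=O)OC=C
Why: Lipase-catalysed kinetic resolution by enantioselective transesterification: by the empirical size rule for secondary alcohols the enzyme should acetylate the (2R) carbinol (large ester-bearing C1 side, medium C3 methylene side), the mirror-image hydroxy ester stays unacylated and is removed by chromatography, and this step sets the absolute configuration of the hydrindane.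

Step 14
Reactants: 19 methyl (1S,2R,3aS,4S,7R,7aS)-2-acetoxy-4-bromo-3a,7-dimethyl-7-(triethylsilyloxy)octahydro-1H-indene-1-carboxylate
Product: 21 methyl (1S,2R,3aS,4S,7R,7aS)-4-bromo-2-(tert-butyldimethylsilyloxy)-3a,7-dimethyl-7-(triethylsilyloxy)octahydro-1H-indene-1-carboxylate, via hydroxy ester 20 (not isolated)
Conditions: K2CO3, MeOH, 0 °C; then tBuMe2SiOTf, 2,6-lutidine, CH2Cl2, 0 °C
Reagents that add atoms: tert-butyldimethylsilyl triflate CC(C)(C)[Si](C)(C)OS(=O)(=O)C(F)(F)F
Why: Cold methanolysis removes the acetate faster than the ester can enolize and eliminate, and the freed secondary hydroxyl is silylated with the silyl triflate; this ether later keeps the C2 oxygen from capturing the C1′ cation and from accepting the acetyl group.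

Step 15
Reactants: 21 methyl (1S,2R,3aS,4S,7R,7aS)-4-bromo-2-(tert-butyldimethylsilyloxy)-3a,7-dimethyl-7-(triethylsilyloxy)octahydro-1H-indene-1-carboxylate
Product: 22 (1S,2R,3aS,4S,7R,7aS)-4-bromo-2-(tert-butyldimethylsilyloxy)-3a,7-dimethyl-7-(triethylsilyloxy)octahydro-1H-indene-1-carbaldehyde
Conditions: iBu2AlH (1.1 equiv), CH2Cl2, −78 °C
Reagents that add atoms: none
Why: Low-temperature reduction with diisobutylaluminium hydride should stop at the aldehyde through the stable tetrahedral aluminium alkoxide; C1 is already the more stable epimer (formyl group trans to C7), so it is not at risk.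

Step 16
Reactants: 23 6-methylhept-5-en-2-one
Product: 24 6-methylhepta-1,5-dien-2-yl trifluoromethanesulfonate
Conditions: LiN(iPr)2, THF, −78 °C; then PhNTf2, −78 → 0 °C
Reagents that add atoms: N-phenylbis(trifluoromethanesulfonimide) O=S(=O)(N(c1ccccc1)S(=O)(=O)C(F)(F)F)C(F)(F)F
Why: Kinetic deprotonation at the methyl group by the hindered amide base and O-sulfonylation of the less substituted enolate give the terminal enol triflate.

Step 17
Reactants: 22 (1S,2R,3aS,4S,7R,7aS)-4-bromo-2-(tert-butyldimethylsilyloxy)-3a,7-dimethyl-7-(triethylsilyloxy)octahydro-1H-indene-1-carbaldehyde; 24 6-methylhepta-1,5-dien-2-yl trifluoromethanesulfonate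
Product: 25 1-[4-bromo-2-(tert-butyldimethylsilyloxy)-3a,7-dimethyl-7-(triethylsilyloxy)octahydro-1H-inden-1-yl]-6-methyl-2-methylidenehept-5-en-1-ol (hydrindane as in 22; both C8 epimers)
Conditions: CrCl2 (4 equiv), NiCl2 (1 mol %), DMF, 23 °C
Reagents that add atoms: none
Why: Nozaki–Hiyama–Kishi coupling: nickel-catalysed activation of the enol triflate, transfer to chromium and addition of the alkenylchromium species to the hindered aldehyde form the C8–C1′ bond without touching the silyl ethers, the alkyl bromide or the C1–H; C8 is not controlled here and both epimers are carried on.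

Step 18
Reactants: 25 1-[4-bromo-2-(tert-butyldimethylsilyloxy)-3a,7-dimethyl-7-(triethylsilyloxy)octahydro-1H-inden-1-yl]-6-methyl-2-methylidenehept-5-en-1-ol
Product: 26 1-[4-bromo-2-(tert-butyldimethylsilyloxy)-3a,7-dimethyl-7-(triethylsilyloxy)octahydro-1H-inden-1-yl]-6-methyl-2-methylidenehept-5-en-1-one (hydrindane as in 22)
Conditions: Dess–Martin periodinane, NaHCO3, CH2Cl2, 0 → 23 °C
Reagents that add atoms: none
Why: Dess–Martin oxidation under buffered conditions converges both carbinol epimers on one enone without epimerizing C1 or eliminating the β-silyloxy group.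

Step 19
Reactants: 26 1-[4-bromo-2-(tert-butyldimethylsilyloxy)-3a,7-dimethyl-7-(triethylsilyloxy)octahydro-1H-inden-1-yl]-6-methyl-2-methylidenehept-5-en-1-one
Product: 27 (R)-1-[4-bromo-2-(tert-butyldimethylsilyloxy)-3a,7-dimethyl-7-(triethylsilyloxy)octahydro-1H-inden-1-yl]-6-methyl-2-methylidenehept-5-en-1-ol (hydrindane as in 22; C8 oxygen 1,3-syn to the C2 oxygen)
Conditions: NaBH4, CeCl3·7H2O, MeOH, −78 °C
Reagents that add atoms: none
Why: Luche 1,2-reduction of the enone: hydride should attack the carbonyl anti to the larger α-substituent of C1 (the C7a branch) with the alkenyl group next to the C1 hydrogen, which gives the (8R) carbinol, the epimer opposite to the one favoured when the alkenyl group is the incoming nucleophile in step 17.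

Step 20
Reactants: 27 (R)-1-[4-bromo-2-(tert-butyldimethylsilyloxy)-3a,7-dimethyl-7-(triethylsilyloxy)octahydro-1H-inden-1-yl]-6-methyl-2-methylidenehept-5-en-1-ol
Product: 28 (R)-1-[4-bromo-2-(tert-butyldimethylsilyloxy)-3a,7-dimethyl-7-(triethylsilyloxy)octahydro-1H-inden-1-yl]-6-methyl-2-methylidenehept-5-en-1-yl acetate (hydrindane as in 22)
Conditions: Ac2O, pyridine, 4-(dimethylamino)pyridine (10 mol %), CH2Cl2, 23 °C
Reagents that add atoms: acetic anhydride CC(=O)OC(C)=O
Why: Nucleophile-catalysed acylation of the secondary allylic alcohol installs the C8 acetate, which deactivates the 1,1-disubstituted alkene towards bromenium and serves as the internal nucleophile in step 21.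

Step 21
Reactants: 28 (R)-1-[4-bromo-2-(tert-butyldimethylsilyloxy)-3a,7-dimethyl-7-(triethylsilyloxy)octahydro-1H-inden-1-yl]-6-methyl-2-methylidenehept-5-en-1-yl acetate
Product: 30 (R)-[(1R,4S)-4-bromo-1-hydroxy-3,3-dimethylcyclohexyl][4-bromo-2-(tert-butyldimethylsilyloxy)-3a,7-dimethyl-7-(triethylsilyloxy)octahydro-1H-inden-1-yl]methyl acetate (hydrindane as in 22), via dioxolanylium ion 29 (not isolated)
Conditions: vanadium-dependent bromoperoxidase (enzyme, chosen by screening for the (4′S) bromide), KBr, H2O2 (syringe pump), Na3VO4 (trace), MES buffer pH 6.5–EtOH 3:2, 23 °C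
Reagents that add atoms: potassium bromide [K+].[Br-]; water O
Why: Proposed new method: the vanadate site of the enzyme oxidises bromide with H2O2 to a bound hypobromite that hands bromenium to the most electron-rich π bond, the trisubstituted alkene at the end of the chain, because the 1,1-disubstituted alkene is deactivated by the allylic C8 acetate and every other oxygen is silylated. The bromonium ion is opened at its dimethyl-substituted carbon by the CH2 carbon of the 1,1-disubstituted alkene, which forms the C2′–C3′ bond and closes ring B in a 6-endo mode (both carbons of the nucleophilic alkene become ring members) through a chair with bromine equatorial at C4′. The tertiary C1′ cation is captured from the axial direction by the carbonyl oxygen of the neighbouring C8 acetate to give 1,3-dioxolan-2-ylium ion 29, and water opens this ion at the former acyl carbon, so that C1′ keeps a hydroxyl and the acetyl group returns to the less hindered secondary C8 oxygen. The closest known reaction types are the bromoperoxidase-mediated bromocyclization of nerolidol-type terpene alcohols and the bromonium polyene cyclization with Et2SBr·SbCl5Br; a 1,5-diene ending in an acetoxy-substituted 1,1-disubstituted alkene on a large chiral scaffold has not been cyclized in this way. C4′ is set by the alkene face to which the enzyme delivers bromenium (catalyst control, since the hydrindane stereocentres are too far away), and C1′ follows from C4′ because axial C–O bond formation on the chair leaves the bulky C8 substituent equatorial and the oxygen cis to bromine, while the five-membered acetoxonium ring ties this to the fixed C8 centre. The step needs site selectivity for the terminal alkene and face selectivity at that alkene; the first is secured by the acetate and the silyl ethers of 28, the second rests on the enzyme.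

Step 22
Reactants: 30 (R)-[(1R,4S)-4-bromo-1-hydroxy-3,3-dimethylcyclohexyl][4-bromo-2-(tert-butyldimethylsilyloxy)-3a,7-dimethyl-7-(triethylsilyloxy)octahydro-1H-inden-1-yl]methyl acetate
Product: 31 (R)-[(1S,2R,3aS,4S,7R,7aS)-4-bromo-2,7-dihydroxy-3a,7-dimethyloctahydro-1H-inden-1-yl][(1R,4S)-4-bromo-1-hydroxy-3,3-dimethylcyclohexyl]methyl acetate (CNP0166243.1)
Conditions: HF·pyridine, pyridine, THF, 0 → 23 °C
Reagents that add atoms: none
Why: Fluoride-mediated desilylation removes the secondary tert-butyldimethylsilyl and the tertiary triethylsilyl ether; the buffered, non-basic medium should leave the C8 acetate in place (no acyl shift to the C2 hydroxyl) and should not ionize the tertiary alcohols or the bromides.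

**Compound list**
1 | tert-butyl(but-3-yn-1-yloxy)diphenylsilane | C#CCCO[Si](c1ccccc1)(c1ccccc1)C(C)(C)C | starting material
2 | (E)-[4-(tert-butyldiphenylsilyloxy)-2-methylbut-1-en-1-yl]dimethylalane | C/C(=C\[Al](C)C)CCO[Si](c1ccccc1)(c1ccccc1)C(C)(C)C | intermediate
3 | (E)-5-[(tert-butyldiphenylsilyl)oxy]-3-methylpent-2-en-1-ol | C/C(=C\CO)CCO[Si](c1ccccc1)(c1ccccc1)C(C)(C)C | intermediate
4 | (E)-[(5-bromo-3-methylpent-3-en-1-yl)oxy](tert-butyl)diphenylsilane | C/C(=C\CBr)CCO[Si](c1ccccc1)(c1ccccc1)C(C)(C)C | intermediate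
5 | allyl acetoacetate (prop-2-en-1-yl 3-oxobutanoate) | C=CCOC(=O)CC(C)=O | starting material
6 | sodium lithium dianion of allyl acetoacetate | C=CCOC(=O)[CH-]C(=O)[CH2-].[Na+].[Li+] | intermediate
7 | allyl (E)-9-[(tert-butyldiphenylsilyl)oxy]-7-methyl-3-oxonon-6-enoate | C=CCOC(=O)CC(=O)CC/C=C(\C)CCO[Si](c1ccccc1)(c1ccccc1)C(C)(C)C | intermediate
8 | racemic allyl 3-bromo-2-methyl-6-oxo-2-[2-(tert-butyldiphenylsilyloxy)ethyl]cyclohexane-1-carboxylate (Br equatorial cis to the ring methyl; ester equatorial) | CC(C)(C)[Si](OCC[C@]1(C)[C@@H](Br)CCC(=O)[C@H]1C(=O)OCC=C)(c1ccccc1)c1ccccc1 | intermediate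
9 | racemic 2-allyl-4-bromo-3-methyl-3-[2-(tert-butyldiphenylsilyloxy)ethyl]cyclohexan-1-one (allyl trans to the arm) | CC(C)(C)[Si](OCC[C@]1(C)[C@@H](Br)CCC(=O)[C@H]1CC=C)(c1ccccc1)c1ccccc1 | intermediate
10 | racemic 2-allyl-4-bromo-1,3-dimethyl-3-[2-(tert-butyldiphenylsilyloxy)ethyl]cyclohexan-1-ol (hydroxyl axial; cis to the 3-methyl) | CC(C)(C)[Si](OCC[C@]1(C)[C@@H](Br)CC[C@@](C)(O)[C@H]1CC=C)(c1ccccc1)c1ccccc1 | intermediate
11 | racemic 2-allyl-4-bromo-3-(2-hydroxyethyl)-1,3-dimethylcyclohexan-1-ol | OCC[C@]1(C)[C@@H](Br)CC[C@@](C)(O)[C@H]1CC=C | intermediate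
12 | racemic 2-allyl-4-bromo-1,3-dimethyl-1-(triethylsilyloxy)-3-[2-(triethylsilyloxy)ethyl]cyclohexane | CC[Si](CC)(CC)OCC[C@]1(C)[C@@H](Br)CC[C@@](C)(O[Si](CC)(CC)CC)[C@H]1CC=C | intermediate
13 | racemic methyl 2-[3-bromo-2,6-dimethyl-6-(triethylsilyloxy)-2-[2-(triethylsilyloxy)ethyl]cyclohexyl]acetate | CC[Si](CC)(CC)OCC[C@]1(C)[C@@H](Br)CC[C@@](C)(O[Si](CC)(CC)CC)[C@H]1CC(=O)OC | intermediate
14 | trimethylsilyl ketene acetal of 13 | CC[Si](CC)(CC)OCC[C@]1(C)[C@@H](Br)CC[C@@](C)(O[Si](CC)(CC)CC)[C@H]1C=C(OC)O[Si](C)(C)C | intermediate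
15 | racemic methyl 2-bromo-2-[3-bromo-2,6-dimethyl-6-(triethylsilyloxy)-2-[2-(triethylsilyloxy)ethyl]cyclohexyl]acetate (both epimers at CHBr) | CC[Si](CC)(CC)OCC[C@]1(C)[C@@H](Br)CC[C@@](C)(O[Si](CC)(CC)CC)[C@H]1C(Br)C(=O)OC | intermediate
16 | racemic methyl 2-bromo-2-[3-bromo-2,6-dimethyl-2-(2-oxoethyl)-6-(triethylsilyloxy)cyclohexyl]acetate | O=CC[C@]1(C)[C@@H](Br)CC[C@@](C)(O[Si](CC)(CC)CC)[C@H]1C(Br)C(=O)OC | intermediate
17 | samarium enolate of the debrominated ester of 16 | O=CC[C@]1(C)[C@@H](Br)CC[C@@](C)(O[Si](CC)(CC)CC)[C@H]1C=C(OC)O[Sm](I)I | intermediate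
18 | racemic methyl (1S*,2R*,3aS*,4S*,7R*,7aS*)-4-bromo-2-hydroxy-3a,7-dimethyl-7-(triethylsilyloxy)octahydro-1H-indene-1-carboxylate | COC(=O)[C@@H]1[C@H](O)C[C@]2(C)[C@@H](Br)CC[C@@](C)(O[Si](CC)(CC)CC)[C@@H]12 | intermediate
19 | methyl (1S,2R,3aS,4S,7R,7aS)-2-acetoxy-4-bromo-3a,7-dimethyl-7-(triethylsilyloxy)octahydro-1H-indene-1-carboxylate | COC(=O)[C@@H]1[C@H](OC(C)=O)C[C@]2(C)[C@@H](Br)CC[C@@](C)(O[Si](CC)(CC)CC)[C@@H]12 | intermediate
20 | methyl (1S,2R,3aS,4S,7R,7aS)-4-bromo-2-hydroxy-3a,7-dimethyl-7-(triethylsilyloxy)octahydro-1H-indene-1-carboxylate (single enantiomer) | COC(=O)[C@@H]1[C@H](O)C[C@]2(C)[C@@H](Br)CC[C@@](C)(O[Si](CC)(CC)CC)[C@@H]12 | intermediate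
21 | methyl (1S,2R,3aS,4S,7R,7aS)-4-bromo-2-(tert-butyldimethylsilyloxy)-3a,7-dimethyl-7-(triethylsilyloxy)octahydro-1H-indene-1-carboxylate | COC(=O)[C@@H]1[C@H](O[Si](C)(C)C(C)(C)C)C[C@]2(C)[C@@H](Br)CC[C@@](C)(O[Si](CC)(CC)CC)[C@@H]12 | intermediate
22 | (1S,2R,3aS,4S,7R,7aS)-4-bromo-2-(tert-butyldimethylsilyloxy)-3a,7-dimethyl-7-(triethylsilyloxy)octahydro-1H-indene-1-carbaldehyde | O=C[C@@H]1[C@H](O[Si](C)(C)C(C)(C)C)C[C@]2(C)[C@@H](Br)CC[C@@](C)(O[Si](CC)(CC)CC)[C@@H]12 | intermediate
23 | 6-methylhept-5-en-2-one | CC(=O)CCC=C(C)C | starting material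
24 | 6-methylhepta-1,5-dien-2-yl trifluoromethanesulfonate | C=C(CCC=C(C)C)OS(=O)(=O)C(F)(F)F | intermediate
25 | C8 carbinols (both epimers) from 22 and 24 | OC([C@@H]1[C@H](O[Si](C)(C)C(C)(C)C)C[C@]2(C)[C@@H](Br)CC[C@@](C)(O[Si](CC)(CC)CC)[C@@H]12)C(=C)CCC=C(C)C | intermediate
26 | C8 enone | O=C([C@@H]1[C@H](O[Si](C)(C)C(C)(C)C)C[C@]2(C)[C@@H](Br)CC[C@@](C)(O[Si](CC)(CC)CC)[C@@H]12)C(=C)CCC=C(C)C | intermediate
27 | (8R) carbinol | O[C@H]([C@@H]1[C@H](O[Si](C)(C)C(C)(C)C)C[C@]2(C)[C@@H](Br)CC[C@@](C)(O[Si](CC)(CC)CC)[C@@H]12)C(=C)CCC=C(C)C | intermediate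
28 | (8R) acetate bearing the 6-methylhepta-1,5-dien-2-yl chain (precursor of the key step) | CC(=O)O[C@H]([C@@H]1[C@H](O[Si](C)(C)C(C)(C)C)C[C@]2(C)[C@@H](Br)CC[C@@](C)(O[Si](CC)(CC)CC)[C@@H]12)C(=C)CCC=C(C)C | intermediate
29 | 2-methyl-1,3-dioxolan-2-ylium ion spanning C8 and C1′ of bromocyclized ring B | CC5=[O+][C@@]6(CC[C@H](Br)C(C)(C)C6)[C@H](O5)[C@@H]1[C@H](O[Si](C)(C)C(C)(C)C)C[C@]2(C)[C@@H](Br)CC[C@@](C)(O[Si](CC)(CC)CC)[C@@H]12 | intermediate
30 | bis-silyl ether of the target (C2 tert-butyldimethylsilyl; C7 triethylsilyl) | CC(=O)O[C@H]([C@@H]1[C@H](O[Si](C)(C)C(C)(C)C)C[C@]2(C)[C@@H](Br)CC[C@@](C)(O[Si](CC)(CC)CC)[C@@H]12)[C@@]1(O)CC[C@H](Br)C(C)(C)C1 | intermediate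
31 | (R)-[(1S,2R,3aS,4S,7R,7aS)-4-bromo-2,7-dihydroxy-3a,7-dimethyloctahydro-1H-inden-1-yl][(1R,4S)-4-bromo-1-hydroxy-3,3-dimethylcyclohexyl]methyl acetate (CNP0166243.1) | CC(=O)O[C@H]([C@@H]1[C@H](O)C[C@]2(C)[C@@H](Br)CC[C@@](C)(O)[C@@H]12)[C@@]1(O)CC[C@H](Br)C(C)(C)C1 | target

**Step count and risks**
Total: 22 steps. Longest linear sequence: 21 steps (steps 1–15 and 17–22; step 16 makes the coupling partner).

Steps most likely to fail:

Step 21 (Proposed new method): the enzyme may not accept the large lipophilic substrate, or may release free hypobromous acid, so that bromenium transfer loses its face selectivity and C4′ and C1′ form as a mixture. The fallback uses known chemistry and sets out from 28, which is treated with the stoichiometric bromenium reagent Et2SBr·SbCl5Br in MeNO2 at −25 °C and then with aqueous NaHCO3 (reagent-induced bromonium polyene cyclization with acetate-assisted capture). Face selection is given up, so 30 should form beside its (1′S,4′R) ring-B diastereomer F1; the two are separated by preparative HPLC and 30 re-enters the route at step 22.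

Step 4: capture of the bromonium ion by the keto oxygen instead of the enol carbon, or bromination of the enol itself, may divert the substrate. The fallback sets out from 7: mercury-induced cyclization with Hg(OTf)2 and N,N-dimethylaniline in MeNO2, followed by aqueous NaBr, which is an established carbon-selective closure for β-keto esters, would give the equatorial organomercury bromide F2. Bromodemercuration of F2 with Br2 and LiBr in pyridine under O2 returns to 8.

Step 19: hydride delivery may show poor or reversed facial selectivity if the silyloxy-bearing C2 side, and not the C7a side, acts as the larger group at C1. The fallback sets out from 26: the reduction product is then mainly the (8S) carbinol F3 (which is also the expected major epimer of step 17). F3 is converted in one operation into 28 by a Mitsunobu reaction with acetic acid (PPh3, diisopropyl azodicarboxylate, toluene, 0 °C), which inverts C8 and installs the acetate at the same time.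

Further compounds
F1 | step 21 | (1′S,4′R) ring-B diastereomer of 30 | CC(=O)O[C@H]([C@@H]1[C@H](O[Si](C)(C)C(C)(C)C)C[C@]2(C)[C@@H](Br)CC[C@@](C)(O[Si](CC)(CC)CC)[C@@H]12)[C@]1(O)CC[C@@H](Br)C(C)(C)C1
F2 | step 4 | racemic allyl 3-(bromomercurio)-2-methyl-6-oxo-2-[2-(tert-butyldiphenylsilyloxy)ethyl]cyclohexane-1-carboxylate | CC(C)(C)[Si](OCC[C@]1(C)[C@@H]([Hg]Br)CCC(=O)[C@H]1C(=O)OCC=C)(c1ccccc1)c1ccccc1
F3 | step 19 | (8S) epimer of carbinol 27 | O[C@@H]([C@@H]1[C@H](O[Si](C)(C)C(C)(C)C)C[C@]2(C)[C@@H](Br)CC[C@@](C)(O[Si](CC)(CC)CC)[C@@H]12)C(=C)CCC=C(C)C
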